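Readings and results come from a simulation for substances that don't exist; noise was put on by code.

The question was which of violet, grey, red and teal, alike but for temperature, would stand highest after 12 h in excess of left-handed over right-handed product. I took excess as a share of the product, left minus right over left plus right, the usual enantiomeric excess.

in all of them: left-handed substrate 10 mM; right-handed substrate 10 mM; impurity 31 µM

| flask | solid reagent | free catalyst | racemization catalyst | temperature | remark | time |
|---|---|---|---|---|---|---|
| alpha | 40 mM | 0.50 mM | 0.14 mM | −14 °C | run made earlier |  |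
| delta | 40 mM | 0.50 mM | 0.32 mM | 11 °C | run made earlier |  |
| eta | 40 mM | 0.75 mM | 0.21 mM | −14 °C | run made earlier |  |
| violet | 40.0 mM | 0.50 mM | 0.21 mM | 20 °C |  | 12 h |
| grey | 40.0 mM | 0.50 mM | 0.21 mM | −25 °C |  | 12 h |
| red | 40.0 mM | 0.50 mM | 0.21 mM | −10 °C |  | 12 h |
| teal | 40.0 mM | 0.50 mM | 0.21 mM | 5 °C |  | 12 h |

| run | time / h | left-handed product / % | right-handed product / % |
|---|---|---|---|
| alpha | 8.00 | 1.8 | 0 |
| alpha | 15.0 | 4.2 | 1.0 |
| alpha | 20.0 | 4.7 | 0.7 |
| alpha | 25.0 | 6.5 | 2.6 |
| alpha | 30.0 | 9.1 | 1.6 |
| alpha | 40.0 | 11.7 | 0.8 |
| delta | 0.833 | 0 | 0 |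
| delta | 1.50 | 1.6 | 2.2 |
| delta | 2.50 | 1.5 | 0 |
| delta | 4.00 | 4.3 | 1.1 |
| delta | 6.00 | 5.8 | 2.4 |
| delta | 12.0 | 9.2 | 3.7 |
| eta | 4.00 | 1.5 | 0.3 |
| eta | 10.0 | 3.9 | 0 |
| eta | 15.0 | 4.0 | 1.0 |
| eta | 25.0 | 9.0 | 2.8 |
| eta | 40.0 | 15.8 | 2.8 |

(scatter of a reading: 1 percentage point)

- free catalyst is single-handed; left-handed substrate and right-handed substrate are mirror images of each other, charged as a racemate, each of them at the stated concentration
- as a solid, counted per litre of solution: solid reagent
- the numbers in the tables scatter with a standard deviation of 1 percentage point
- steps thought possible: partner + free catalyst + left-handed substrate -> free catalyst + left-handed product; partner + free catalyst + right-handed substrate -> free catalyst + right-handed product; left-handed substrate + racemization catalyst <-> right-handed substrate + racemization catalyst; solid reagent <-> partner; 2 racemization catalyst <-> resting dimer; racemization catalyst + impurity -> spent catalyst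
- at the start none of the solid reagent is in solution
- an excess is below zero if the other one leads

- the best flask by excess of left-handed product over right-handed product; "all alike" if 1.5 percentage points covers them all (violet / grey / red / teal / all alike)
- excess of left-handed product over right-handed product at the end, violet
- excess of left-handed product over right-handed product at the end, grey
- excess of left-handed product over right-handed product at the end, red
- excess of left-handed product over right-handed product at the end, teal

Both product steps carry the same partner and the same free catalyst, so these cancel when one rate is divided by the other. While the two substrates stay near equal, that quotient integrates in closed form: the products stand in a constant ratio s, the selectivity factor.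

    excess = (s − 1)/(s + 1)

I turned the settings in order. Time, by hand, grows both products and, while the two substrates stay near equal, leaves s alone. Free catalyst, by hand, scales both rates alike. From alpha to eta it rose from 0.50 mM to 0.75 mM, with racemization catalyst rising from 0.14 mM to 0.21 mM, and the summed tables gave s of 5.67 and 4.96, which I could not separate at a scatter of 1 percentage point per reading.

Temperature is different: two steps with unequal activation energies part as it moves. Alpha and eta pooled read s = 5.31 at −14 °C, higher than the 2.38 read from delta at 11 °C. Delta also carried 0.32 mM of racemization catalyst against 0.14 mM and 0.21 mM in alpha and eta; I set that difference aside by choice and reckoned the fall in s on temperature. The gap in activation energy, right-handed step minus left-handed, follows: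

    gap = R·ln(s cold/s warm)/(1/T cold − 1/T warm) = 19.6 kJ mol⁻¹
    s(T) = s cold·exp[(gap/R)(1/T − 1/T cold)]

    grey, −25 °C: s = 7.95, excess 77.6 %
    red, −10 °C: s = 4.62, excess 64.4 %
    teal, 5 °C: s = 2.85, excess 48.1 %
    violet, 20 °C: s = 1.85, excess 29.7 %

So I chose grey.

The forecast differed: violet, with 5.8 % for violet, 1.6 % for grey, 3.2 % for red and 4.9 % for teal, on the ground “Rising rate outweighs falling selectivity”.

The flasks gave grey at 75.4 %, then red at 64.6 %, teal at 51.9 % and violet at 38.5 %.

    partner + free catalyst + left-handed substrate → free catalyst + left-handed product (k = 260 M⁻² min⁻¹, Ea = 36.0 kJ mol⁻¹)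
    partner + free catalyst + right-handed substrate → free catalyst + right-handed product (k = 110 M⁻² min⁻¹, Ea = 51.0 kJ mol⁻¹)
    left-handed substrate + racemization catalyst ⇌ right-handed substrate + racemization catalyst, rate k3*[racemization catalyst]*[left-handed substrate] forward; the back reaction follows from the equilibrium constant (k = 14.0 M⁻¹ min⁻¹, Ea = 53.0 kJ mol⁻¹)
    solid reagent ⇌ partner, rate k4*(cs4 - [partner]) while solid is left; crystals form when [partner] > cs4 (solubility = 7.40 mM, k = 0.00240 min⁻¹)
    2 racemization catalyst ⇌ resting dimer, settled at all times (K = 4600 M⁻¹, ΔH = 0 kJ mol⁻¹)
    racemization catalyst + impurity → spent catalyst (k = 2700 M⁻¹ min⁻¹, Ea = 52.0 kJ mol⁻¹)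
    (constants at 20 °C)

Grey held 1.21 % left-handed and 0.169 % right-handed product, a difference of 1 point of the charge but 75.4 % as a share of product. The same flask as violet, run at −5 °C, reckons by the gap to s = 3.91, an excess of 59.3 %; that flask stood at 60.6 %.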